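**Plan**

1. Retrosynthetic cuts, in order: the O7 benzyl ether and the primary acetate; the C3–CHO bond (formyl carbon put onto the C3=C4 styrene bond); the bond from C1 of ring B to the 3,4-dimethoxyphenyl ring together with C2–H; the oxazoline (back to a methyl ester); ring B of a naphthalene at C1–C2 and C4–C4a.
2. Enabling feature (locants: aryl on C1, CH2OH on C2, CHO on C3, OH on C7, OMe on C8): in ring B only C1 and C2 are sp3, C3=C4 is a styrene bond on benzo ring A, and C2 carries a carboxyl-derived carbon. Ring B is therefore a 2-naphthoic acid ring that has taken up an aryl anion at C1 and a proton at C2. C4 is para (through C4a) to O7, so C3 is nucleophilic for a late formylation.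
3. Forward order: ring A is bought with both oxygens; ring B is built flat and aromatic by aldol addition and Friedel–Crafts benzannulation; the ester becomes a chiral 2-oxazoline; the aryllithium dearomatizes ring B at C1 and joins the pendant ring; the oxazoline carbon is unmasked and reduced to CH2OH; C3 is formylated; acetate and benzyl are removed.
4. Stereochemistry: C1 comes from the (S)-tert-leucinol oxazoline (aryl transfer anti to tert-butyl). C2 is set by equilibration of the C2 aldehyde to the trans epimer, favoured because the peri 8-methoxy group holds the C1 aryl pseudo-axial, and is then locked by reduction.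

Key step: step 7

Assumption: in step 7 the aryllithium bound to the oxazoline nitrogen is delivered to the naphthalene face opposite the tert-butyl group, so the (S)-auxiliary is the one that leads to (1S).

**Route**

Step 1
Reactants: 1 2,3-dihydroxybenzaldehyde
Product: 2 3-(benzyloxy)-2-hydroxybenzaldehyde
Conditions: NaH (2.2 equiv), DMSO, rt; BnBr (1.0 equiv), rt
Reagents that add atoms: benzyl bromide, BrCc1ccccc1
Why: Williamson ether synthesis on the dianion, in which the C3 phenoxide (not conjugated with the formyl group) is the more nucleophilic oxygen and should be benzylated selectively.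

Step 2
Reactants: 2 3-(benzyloxy)-2-hydroxybenzaldehyde
Product: 3 3-(benzyloxy)-2-methoxybenzaldehyde
Conditions: MeI, K2CO3, DMF, rt
Reagents that add atoms: iodomethane, CI
Why: Williamson O-methylation of the remaining phenol under standard carbonate conditions.

Step 3
Reactants: 3 3-(benzyloxy)-2-methoxybenzaldehyde; 4 methyl 4,4-dimethoxybutanoate
Product: 5 methyl 2-{[3-(benzyloxy)-2-methoxyphenyl](hydroxy)methyl}-4,4-dimethoxybutanoate (diastereomer mixture)
Conditions: LiN(iPr)2, THF, −78 °C; then 3, −78 °C; AcOH quench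
Reagents that add atoms: none
Why: Directed aldol addition of the lithium ester enolate to the non-enolizable aldehyde; the diastereomer ratio does not matter because both new sp3 carbons become aromatic in step 4.

Step 4
Reactants: 5 methyl 2-{[3-(benzyloxy)-2-methoxyphenyl](hydroxy)methyl}-4,4-dimethoxybutanoate
Product: 7 methyl 7-(benzyloxy)-8-methoxynaphthalene-2-carboxylate, via benzylidene ester 6 (not isolated)
Conditions: TsOH·H2O (0.2 equiv), ClCH2CH2Cl, 70 °C
Reagents that add atoms: none
Why: Acid-catalysed cyclodehydration (Bradsher-type intramolecular Friedel–Crafts reaction) in which the oxocarbenium ion from the acetal attacks the only free ortho position of ring A, para to the benzyloxy group, and loss of water and methanol aromatizes ring B.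

Step 5
Reactants: 7 methyl 7-(benzyloxy)-8-methoxynaphthalene-2-carboxylate; 8 (2S)-2-amino-3,3-dimethylbutan-1-ol ((S)-tert-leucinol)
Product: 9 7-(benzyloxy)-N-[(2S)-1-hydroxy-3,3-dimethylbutan-2-yl]-8-methoxynaphthalene-2-carboxamide
Conditions: AlMe3 (3 equiv), PhMe, 0 → 90 °C; aq. KNaC4H4O6 work-up
Reagents that add atoms: none
Why: Aluminium-amide aminolysis of the methyl ester by the amino group of 8; the stereocentre of 8 is not touched.

Step 6
Reactants: 9 7-(benzyloxy)-N-[(2S)-1-hydroxy-3,3-dimethylbutan-2-yl]-8-methoxynaphthalene-2-carboxamide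
Product: 11 (4S)-2-[7-(benzyloxy)-8-methoxynaphthalen-2-yl]-4-tert-butyl-4,5-dihydro-1,3-oxazole, via mesylate 10 (not isolated)
Conditions: MsCl, Et3N, CH2Cl2, 0 → 40 °C
Reagents that add atoms: none
Why: O-mesylation followed by intramolecular O-alkylation by the amide oxygen (cyclodehydration to the 2-oxazoline), which leaves the stereocentre untouched.

Step 7
Reactants: 11 (4S)-2-[7-(benzyloxy)-8-methoxynaphthalen-2-yl]-4-tert-butyl-4,5-dihydro-1,3-oxazole; 12 4-bromo-1,2-dimethoxybenzene
Product: 15 (4S)-2-[(1S)-7-(benzyloxy)-1-(3,4-dimethoxyphenyl)-8-methoxy-1,2-dihydronaphthalen-2-yl]-4-tert-butyl-4,5-dihydro-1,3-oxazole as the mixture of C2 epimers, via aryllithium 13 (not isolated), via lithium azaenolate 14 (not isolated)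
Conditions: 12, t-BuLi (2 equiv per 12), THF, −78 °C; then 11, −78 → −30 °C; AcOH, −78 °C
Reagents that add atoms: none
Why: Aryllithium 13 binds to the oxazoline nitrogen in the rotamer with N syn to C1 and transfers the aryl group to C1 in a 1,4-addition across N=C–C2=C1, which breaks the aromaticity of ring B only and leaves the lithium azaenolate 14 with the C3=C4 styrene bond in place; C-protonation of 14 at C2 gives 15. The closest known reaction type is the tandem addition of organolithium reagents to chiral 2-oxazolinylnaphthalenes (oxazoline-mediated dearomatizing conjugate addition). No ring is closed. C1 is controlled by the (4S)-tert-butyl group of the auxiliary, which keeps the nitrogen-bound aryllithium on the opposite face and should give (1S), whereas C2 is not fixed here, because protonation anti to the pseudo-axial aryl group is expected to favour the cis epimer, and it is set in step 9. The step needs attack at C1 and not at C3, at the oxazoline carbon or at C8 with loss of methoxide: attack at C1 alone keeps ring A benzenoid, the oxazoline C=N is hindered and poorly electrophilic, and the 8-methoxy group is not ortho to the oxazoline. Halogen–lithium exchange with two equivalents of t-BuLi leaves no alkyl halide that could alkylate 14.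

Step 8
Reactants: 15 (4S)-2-[(1S)-7-(benzyloxy)-1-(3,4-dimethoxyphenyl)-8-methoxy-1,2-dihydronaphthalen-2-yl]-4-tert-butyl-4,5-dihydro-1,3-oxazole (C2 epimers)
Product: 18 (1S)-7-(benzyloxy)-1-(3,4-dimethoxyphenyl)-8-methoxy-1,2-dihydronaphthalene-2-carbaldehyde as the mixture of C2 epimers, via oxazolinium triflate 16 (not isolated), via N-methyloxazolidine 17 (not isolated)
Conditions: MeOTf, CH2Cl2, 0 °C → rt; NaBH4, THF/MeOH, 0 °C; (CO2H)2, THF/H2O, rt
Reagents that add atoms: water, O
Why: N-methylation turns the oxazoline C=N into an iminium ion that NaBH4 reduces to the aminal, and mild acid hydrolysis releases the aldehyde and the amino alcohol (standard oxazoline-to-aldehyde unmasking), with C1 untouched.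

Step 9
Reactants: 18 (1S)-7-(benzyloxy)-1-(3,4-dimethoxyphenyl)-8-methoxy-1,2-dihydronaphthalene-2-carbaldehyde (C2 epimers)
Product: 20 [(1S,2S)-7-(benzyloxy)-1-(3,4-dimethoxyphenyl)-8-methoxy-1,2-dihydronaphthalen-2-yl]methanol (trans), via trans-aldehyde 19 (not isolated)
Conditions: DBU (0.1 equiv), CH2Cl2, 0 °C; then NaBH4, MeOH, −20 °C
Reagents that add atoms: none
Why: Base-catalysed epimerization of the enolizable C2 centre (kinetic α-reprotonation of the dienolate) should funnel the mixture to the trans-diaxial aldehyde 19, in which the formyl group is anti to the aryl group held pseudo-axial by the peri-methoxy group, and carbonyl reduction with NaBH4 in the same flask locks C2.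

Step 10
Reactants: 20 [(1S,2S)-7-(benzyloxy)-1-(3,4-dimethoxyphenyl)-8-methoxy-1,2-dihydronaphthalen-2-yl]methanol
Product: 21 [(1S,2S)-7-(benzyloxy)-1-(3,4-dimethoxyphenyl)-8-methoxy-1,2-dihydronaphthalen-2-yl]methyl acetate
Conditions: Ac2O, pyridine, DMAP (cat.), CH2Cl2, rt
Reagents that add atoms: acetic anhydride, CC(=O)OC(C)=O
Why: DMAP-catalysed acylation protects the hydroxyl group against the chloroiminium reagent of step 11.

Step 11
Reactants: 21 [(1S,2S)-7-(benzyloxy)-1-(3,4-dimethoxyphenyl)-8-methoxy-1,2-dihydronaphthalen-2-yl]methyl acetate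
Product: 23 [(1S,2R)-7-(benzyloxy)-1-(3,4-dimethoxyphenyl)-3-formyl-8-methoxy-1,2-dihydronaphthalen-2-yl]methyl acetate, via iminium chloride 22 (not isolated)
Conditions: POCl3, DMF, 0 → 50 °C; aq. NaOAc, rt
Reagents that add atoms: N,N-dimethylformamide, CN(C)C=O; water, O
Why: Vilsmeier–Haack formylation of an electron-rich styrene, in which the chloroiminium ion attacks C3 because the resulting C4 cation is benzylic and para (through C4a) to the benzyloxy oxygen, loss of the C3 proton restores C3=C4, and hydrolysis of 22 gives the enal without touching C1 or C2.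

Step 12
Reactants: 23 [(1S,2R)-7-(benzyloxy)-1-(3,4-dimethoxyphenyl)-3-formyl-8-methoxy-1,2-dihydronaphthalen-2-yl]methyl acetate
Product: 24 (1S,2R)-7-(benzyloxy)-1-(3,4-dimethoxyphenyl)-2-(hydroxymethyl)-8-methoxy-1,2-dihydronaphthalene-3-carbaldehyde
Conditions: K2CO3 (cat.), MeOH, 0 °C
Reagents that add atoms: none
Why: Base-catalysed transesterification of the primary acetate, under which C2–H, attached to the nodal carbon of the enal, is not acidic and should keep its configuration.

Step 13
Reactants: 24 (1S,2R)-7-(benzyloxy)-1-(3,4-dimethoxyphenyl)-2-(hydroxymethyl)-8-methoxy-1,2-dihydronaphthalene-3-carbaldehyde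
Product: 25 vitekwangin B
Conditions: BCl3, C6HMe5, CH2Cl2, −78 °C; MeOH quench
Reagents that add atoms: none
Why: Lewis-acid debenzylation in which BCl3 activates the aryl benzyl ether and pentamethylbenzene traps the benzyl cation by Friedel–Crafts alkylation, so that at −78 °C the methyl ethers, the enal and the C3=C4 bond (which rules out hydrogenolysis) should survive.

**Compound list**

1 | 2,3-dihydroxybenzaldehyde | O=Cc1cccc(O)c1O | starting material
2 | 3-(benzyloxy)-2-hydroxybenzaldehyde | O=Cc1cccc(OCc2ccccc2)c1O | intermediate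
3 | 3-(benzyloxy)-2-methoxybenzaldehyde | COc1c(C=O)cccc1OCc1ccccc1 | intermediate
4 | methyl 4,4-dimethoxybutanoate | COC(=O)CCC(OC)OC | starting material
5 | methyl 2-{[3-(benzyloxy)-2-methoxyphenyl](hydroxy)methyl}-4,4-dimethoxybutanoate (diastereomer mixture) | COC(=O)C(CC(OC)OC)C(O)c1cccc(OCc2ccccc2)c1OC | intermediate
6 | methyl (E)-2-[3-(benzyloxy)-2-methoxybenzylidene]-4,4-dimethoxybutanoate (not isolated, step 4) | COC(=O)/C(CC(OC)OC)=C/c1cccc(OCc2ccccc2)c1OC | intermediate
7 | methyl 7-(benzyloxy)-8-methoxynaphthalene-2-carboxylate | COC(=O)c1ccc2ccc(OCc3ccccc3)c(OC)c2c1 | intermediate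
8 | (2S)-2-amino-3,3-dimethylbutan-1-ol ((S)-tert-leucinol) | N[C@@H](C(C)(C)C)CO | starting material
9 | 7-(benzyloxy)-N-[(2S)-1-hydroxy-3,3-dimethylbutan-2-yl]-8-methoxynaphthalene-2-carboxamide | COc1c(OCc2ccccc2)ccc2ccc(C(=O)N[C@@H](C(C)(C)C)CO)cc12 | intermediate
10 | O-mesylate of 9 (not isolated, step 6) | COc1c(OCc2ccccc2)ccc2ccc(C(=O)N[C@@H](C(C)(C)C)COS(C)(=O)=O)cc12 | intermediate
11 | (4S)-2-[7-(benzyloxy)-8-methoxynaphthalen-2-yl]-4-tert-butyl-4,5-dihydro-1,3-oxazole | COc1c(OCc2ccccc2)ccc2ccc(C3=N[C@@H](C(C)(C)C)CO3)cc12 | intermediate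
12 | 4-bromo-1,2-dimethoxybenzene | COc1ccc(Br)cc1OC | starting material
13 | 3,4-dimethoxyphenyllithium (not isolated, step 7) | [Li]c1ccc(OC)c(OC)c1 | intermediate
14 | lithium azaenolate from 1,4-addition of 13 to 11, (1S) (not isolated, step 7) | COc1ccc([C@H]2c3c(ccc(OCc4ccccc4)c3OC)C=CC2=C5N([Li])[C@@H](C(C)(C)C)CO5)cc1OC | intermediate
15 | (4S)-2-[(1S)-7-(benzyloxy)-1-(3,4-dimethoxyphenyl)-8-methoxy-1,2-dihydronaphthalen-2-yl]-4-tert-butyl-4,5-dihydro-1,3-oxazole, both C2 epimers | COc1ccc([C@H]2c3c(ccc(OCc4ccccc4)c3OC)C=CC2C5=N[C@@H](C(C)(C)C)CO5)cc1OC | intermediate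
16 | N-methyloxazolinium triflate of 15 (not isolated, step 8) | COc1ccc([C@H]2c3c(ccc(OCc4ccccc4)c3OC)C=CC2C5=[N+](C)[C@@H](C(C)(C)C)CO5)cc1OC.[O-]S(=O)(=O)C(F)(F)F | intermediate
17 | N-methyloxazolidine from 16 (not isolated, step 8) | COc1ccc([C@H]2c3c(ccc(OCc4ccccc4)c3OC)C=CC2C5N(C)[C@@H](C(C)(C)C)CO5)cc1OC | intermediate
18 | (1S)-7-(benzyloxy)-1-(3,4-dimethoxyphenyl)-8-methoxy-1,2-dihydronaphthalene-2-carbaldehyde, both C2 epimers | COc1ccc([C@H]2c3c(ccc(OCc4ccccc4)c3OC)C=CC2C=O)cc1OC | intermediate
19 | (1S,2S)-7-(benzyloxy)-1-(3,4-dimethoxyphenyl)-8-methoxy-1,2-dihydronaphthalene-2-carbaldehyde, trans (not isolated, step 9) | COc1ccc([C@H]2c3c(ccc(OCc4ccccc4)c3OC)C=C[C@@H]2C=O)cc1OC | intermediate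
20 | [(1S,2S)-7-(benzyloxy)-1-(3,4-dimethoxyphenyl)-8-methoxy-1,2-dihydronaphthalen-2-yl]methanol, trans | COc1ccc([C@H]2c3c(ccc(OCc4ccccc4)c3OC)C=C[C@@H]2CO)cc1OC | intermediate
21 | [(1S,2S)-7-(benzyloxy)-1-(3,4-dimethoxyphenyl)-8-methoxy-1,2-dihydronaphthalen-2-yl]methyl acetate | COc1ccc([C@H]2c3c(ccc(OCc4ccccc4)c3OC)C=C[C@@H]2COC(C)=O)cc1OC | intermediate
22 | C3 dimethyliminium chloride from 21 (not isolated, step 11) | COc1ccc([C@H]2c3c(ccc(OCc4ccccc4)c3OC)C=C(C=[N+](C)C)[C@@H]2COC(C)=O)cc1OC.[Cl-] | intermediate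
23 | [(1S,2R)-7-(benzyloxy)-1-(3,4-dimethoxyphenyl)-3-formyl-8-methoxy-1,2-dihydronaphthalen-2-yl]methyl acetate | COc1ccc([C@H]2c3c(ccc(OCc4ccccc4)c3OC)C=C(C=O)[C@@H]2COC(C)=O)cc1OC | intermediate
24 | (1S,2R)-7-(benzyloxy)-1-(3,4-dimethoxyphenyl)-2-(hydroxymethyl)-8-methoxy-1,2-dihydronaphthalene-3-carbaldehyde | COc1ccc([C@H]2c3c(ccc(OCc4ccccc4)c3OC)C=C(C=O)[C@@H]2CO)cc1OC | intermediate
25 | vitekwangin B, (1S,2R)-1-(3,4-dimethoxyphenyl)-7-hydroxy-2-(hydroxymethyl)-8-methoxy-1,2-dihydronaphthalene-3-carbaldehyde | COc1ccc([C@H]2c3c(ccc(O)c3OC)C=C(C=O)[C@@H]2CO)cc1OC | target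

**Step count and risks**

Total step count: 13. Longest linear sequence: 13 steps (from 1; compounds 4, 8 and 12 are bought).

The three steps most likely to fail:

Step 7. The risk is poor facial selectivity of the aryl transfer, because the peri-methoxy group next to C1 may override delivery anti to the tert-butyl group. The fallback gives up auxiliary control and resolves instead. It sets out from ester 7. Aminolysis with 2-amino-2-methylpropan-1-ol and AlMe3 should give the hydroxyamide F1, and cyclodehydration (MsCl, Et3N) the achiral 4,4-dimethyloxazoline F2. Addition of aryllithium 13 and protonation as in step 7 should give the racemic adduct F3. The operations of steps 8 and 9 should give the racemic aldehyde F4 and then the racemic trans-alcohol F5. Preparative chromatography of F5 on a chiral stationary phase returns the route at alcohol 20.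

Step 9. The risk is migration of the C3=C4 bond into conjugation with the formyl group during base treatment, which would erase C2 and then C1, or an unfavourable trans/cis equilibrium. The fallback sets C2 kinetically. It sets out from oxazoline 11. Azaenolate 14, made as in step 7, is alkylated at C2 with benzyl chloromethyl ether, which should enter anti to the C1 aryl group and give the quaternary oxazoline F6. N-methylation, NaBH4 reduction and hydrolysis as in step 8 should give the non-enolizable aldehyde F7. Tsuji–Wilkinson decarbonylation with RhCl(PPh3)3 (PhCN, 130 °C), which proceeds with retention, should place hydrogen where the formyl group was and give the trans bis-benzyl ether F8. Vilsmeier–Haack formylation as in step 11 should give the enal F9, and BCl3 with pentamethylbenzene (−78 → −30 °C) removes both benzyl groups to return at target 25.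

Step 11. The risk is attack of the chloroiminium ion on the electron-rich aryl rings, or acid-induced aromatization of ring B. The fallback brings in the formyl carbon by palladium catalysis. It sets out from acetate 21. N-bromosuccinimide in aqueous THF (0 °C) should give the bromohydrin F10, with bromine on C3 and hydroxyl on the benzylic C4. Dehydration (TsOH, PhMe, 60 °C) should give the vinyl bromide F11. Reductive carbonylation (Pd(OAc)2, di(1-adamantyl)-n-butylphosphine, CO/H2, TMEDA, PhMe, 100 °C) returns the route at enal acetate 23.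

**Further compounds**

F1 | step 7 | 7-(benzyloxy)-N-(1-hydroxy-2-methylpropan-2-yl)-8-methoxynaphthalene-2-carboxamide | COc1c(OCc2ccccc2)ccc2ccc(C(=O)NC(C)(C)CO)cc12
F2 | step 7 | 2-[7-(benzyloxy)-8-methoxynaphthalen-2-yl]-4,4-dimethyl-4,5-dihydro-1,3-oxazole | COc1c(OCc2ccccc2)ccc2ccc(C3=NC(C)(C)CO3)cc12
F3 | step 7 | racemic 2-[7-(benzyloxy)-1-(3,4-dimethoxyphenyl)-8-methoxy-1,2-dihydronaphthalen-2-yl]-4,4-dimethyl-4,5-dihydro-1,3-oxazole | COc1ccc(C2c3c(ccc(OCc4ccccc4)c3OC)C=CC2C5=NC(C)(C)CO5)cc1OC
F4 | step 7 | racemic 7-(benzyloxy)-1-(3,4-dimethoxyphenyl)-8-methoxy-1,2-dihydronaphthalene-2-carbaldehyde | COc1ccc(C2c3c(ccc(OCc4ccccc4)c3OC)C=CC2C=O)cc1OC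
F5 | step 7 | racemic trans-[7-(benzyloxy)-1-(3,4-dimethoxyphenyl)-8-methoxy-1,2-dihydronaphthalen-2-yl]methanol | COc1ccc(C2c3c(ccc(OCc4ccccc4)c3OC)C=CC2CO)cc1OC
F6 | step 9 | (4S)-2-[(1S)-7-(benzyloxy)-2-(benzyloxymethyl)-1-(3,4-dimethoxyphenyl)-8-methoxy-1,2-dihydronaphthalen-2-yl]-4-tert-butyl-4,5-dihydro-1,3-oxazole, benzyloxymethyl anti to the aryl group | COc1ccc([C@H]2c3c(ccc(OCc4ccccc4)c3OC)C=C[C@]2(C5=N[C@@H](C(C)(C)C)CO5)COCc6ccccc6)cc1OC
F7 | step 9 | (1S)-7-(benzyloxy)-2-(benzyloxymethyl)-1-(3,4-dimethoxyphenyl)-8-methoxy-1,2-dihydronaphthalene-2-carbaldehyde, benzyloxymethyl anti to the aryl group | COc1ccc([C@H]2c3c(ccc(OCc4ccccc4)c3OC)C=C[C@]2(C=O)COCc5ccccc5)cc1OC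
F8 | step 9 | trans-(1S)-7-(benzyloxy)-2-(benzyloxymethyl)-1-(3,4-dimethoxyphenyl)-8-methoxy-1,2-dihydronaphthalene | COc1ccc([C@H]2c3c(ccc(OCc4ccccc4)c3OC)C=C[C@@H]2COCc5ccccc5)cc1OC
F9 | step 9 | trans-(1S)-7-(benzyloxy)-2-(benzyloxymethyl)-1-(3,4-dimethoxyphenyl)-8-methoxy-1,2-dihydronaphthalene-3-carbaldehyde | COc1ccc([C@H]2c3c(ccc(OCc4ccccc4)c3OC)C=C(C=O)[C@@H]2COCc5ccccc5)cc1OC
F10 | step 11 | [(1S)-7-(benzyloxy)-3-bromo-1-(3,4-dimethoxyphenyl)-4-hydroxy-8-methoxy-1,2,3,4-tetrahydronaphthalen-2-yl]methyl acetate, trans at C1/C2 | COc1ccc([C@H]2c3c(ccc(OCc4ccccc4)c3OC)C(O)C(Br)[C@@H]2COC(C)=O)cc1OC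
F11 | step 11 | [(1S)-7-(benzyloxy)-3-bromo-1-(3,4-dimethoxyphenyl)-8-methoxy-1,2-dihydronaphthalen-2-yl]methyl acetate, trans at C1/C2 | COc1ccc([C@H]2c3c(ccc(OCc4ccccc4)c3OC)C=C(Br)[C@@H]2COC(C)=O)cc1OC
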